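The route rests on cutting ring C of the flavanone at O1–C8a and at C4–C4a. This turns ring A into a 3,5-dioxygenated benzyne and leaves an open-chain anti-aldol unit that already carries C2 and C3. In the key step fluoride unmasks a β-silyloxy Weinreb amide and an o-silylaryl triflate side by side. The C2 alkoxide adds to the aryne and the C4a carbanion closes onto the C4 amide carbonyl. The step exploits the C5 oxygen of ring A beside C4a, which polarises the C4a–C8a aryne bond so that oxygen enters at C8a only. An auxiliary-controlled aldol sets both stereocentres, a late Heck reaction adds the chalcone arm, and acid removes six MOM groups.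

Key step: step 9

Assumption: the MgCl2-catalysed anti-aldol of 6 is taken to follow the chelated (Z)-enolate model known for N-propionyl oxazolidinones (the facial sense of imide alkylation), so that the (R)-auxiliary gives the (2S,3R) adduct.

Step 1
Reactants: 1 2-(5-bromo-2-hydroxyphenyl)acetic acid
Product: 3 2-[5-bromo-2-(methoxymethoxy)phenyl]acetic acid, via MOM ester 2 (not isolated)
Conditions: MOMCl (2.5 equiv), iPr2NEt, CH2Cl2, 0 °C to rt; then LiOH, THF/H2O, rt; cold 1 M HCl to pH 4
Reagents that add atoms: chloromethyl methyl ether (MOMCl), COCCl; lithium hydroxide, [Li+].[OH-]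
Why: Acetal-type O-alkylation (Williamson etherification) caps both acidic oxygens, and saponification then cleaves only the far more labile acyloxymethyl ester, so the acid should be freed while the aryl MOM ether and the bromide stay untouched.

Step 2
Reactants: 3 2-[5-bromo-2-(methoxymethoxy)phenyl]acetic acid; 4 (R)-4-benzyloxazolidin-2-one
Product: 6 (R)-4-benzyl-3-{2-[5-bromo-2-(methoxymethoxy)phenyl]acetyl}oxazolidin-2-one, via mixed anhydride 5 (not isolated)
Conditions: PivCl, Et3N, THF, −20 °C; then LiCl, 4, rt
Reagents that add atoms: none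
Why: N-Acylation of the oxazolidinone through the mixed pivalic anhydride under LiCl/Et3N activation is the standard entry to Evans imides, attack falls on the less hindered arylacetyl carbonyl, and the only stereocentre is bought in with 4.

Step 3
Reactants: 6 (R)-4-benzyl-3-{2-[5-bromo-2-(methoxymethoxy)phenyl]acetyl}oxazolidin-2-one; 7 4-(methoxymethoxy)benzaldehyde
Product: 9 (R)-4-benzyl-3-{(2S,3R)-2-[5-bromo-2-(methoxymethoxy)phenyl]-3-hydroxy-3-[4-(methoxymethoxy)phenyl]propanoyl}oxazolidin-2-one, via silyl ether 8 (not isolated)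
Conditions: MgCl2 (0.2 equiv), Et3N, TMSCl, EtOAc, rt; then citric acid (cat.), MeOH, rt
Reagents that add atoms: none
Why: Magnesium-halide-catalysed Evans anti-aldol reaction: soft enolisation of the acidic arylacetyl imide gives the chelated (Z)-magnesium enolate, the non-enolisable aldehyde adds through a boat-like transition state on the face away from the benzyl group, silylation of the aldolate releases the catalyst, and the auxiliary thus sets both new centres as (2S,3R) before mild methanolysis removes the silyl group without harm to the MOM ethers.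

Step 4
Reactants: 9 anti-aldol imide
Product: 10 (2S,3R)-2-[5-bromo-2-(methoxymethoxy)phenyl]-3-hydroxy-N-methoxy-3-[4-(methoxymethoxy)phenyl]-N-methylpropanamide
Conditions: MeNHOMe·HCl, AlMe3, CH2Cl2, −10 °C to rt; aq. potassium sodium tartrate
Reagents that add atoms: N,O-dimethylhydroxylamine hydrochloride, CNOC.Cl
Why: Aluminium-amide transamination (Weinreb amide synthesis) is steered to the exocyclic carbonyl by the β-hydroxyl group bound as its aluminium alkoxide and is non-basic enough to leave both stereocentres, the MOM ethers and the bromide alone.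

Step 5
Reactants: 10 β-hydroxy Weinreb amide
Product: 11 (2S,3R)-2-[5-bromo-2-(methoxymethoxy)phenyl]-N-methoxy-3-[4-(methoxymethoxy)phenyl]-N-methyl-3-(trimethylsilyloxy)propanamide
Conditions: TMSCl, imidazole, CH2Cl2, 0 °C
Reagents that add atoms: chlorotrimethylsilane, C[Si](C)(C)Cl
Why: Routine silyl ether formation masks the only O–H proton and installs the fluoride-labile trigger for step 9 without touching a stereocentre.

Step 6
Reactants: 12 phloroglucinol (benzene-1,3,5-triol)
Product: 13 3,5-bis(methoxymethoxy)phenol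
Conditions: MOMCl (2.0 equiv), iPr2NEt, DMF, 0 °C to rt
Reagents that add atoms: chloromethyl methyl ether (MOMCl), COCCl
Why: Stoichiometry-controlled O-alkylation (Williamson type) of a threefold symmetric triol can give only one bis-ether, which should be separable from the mono- and tris-ethers by chromatography.

Step 7
Reactants: 13 3,5-bis(methoxymethoxy)phenol
Product: 14 2-bromo-3,5-bis(methoxymethoxy)phenol
Conditions: NBS, CH2Cl2, −78 to 0 °C
Reagents that add atoms: N-bromosuccinimide, O=C1CCC(=O)N1Br
Why: Electrophilic aromatic bromination of the very electron-rich phenol should favour the two equivalent positions ortho to the small hydroxyl group and para to a MOM ether over the single position crowded between two MOM ethers.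

Step 8
Reactants: 14 2-bromo-3,5-bis(methoxymethoxy)phenol
Product: 17 3,5-bis(methoxymethoxy)-2-(trimethylsilyl)phenyl trifluoromethanesulfonate, via aryl silyl ether 15 (not isolated), via lithium phenoxide 16 (not isolated)
Conditions: HMDS, THF, 65 °C, then evaporate; n-BuLi, THF, −78 °C; Tf2O, −78 °C
Reagents that add atoms: hexamethyldisilazane, C[Si](C)(C)N[Si](C)(C)C; trifluoromethanesulfonic anhydride, O=S(=O)(OS(=O)(=O)C(F)(F)F)C(F)(F)F
Why: O-Silylation, bromine–lithium exchange, retro-Brook 1,3-shift of silicon from oxygen to carbon and triflation of the resulting phenoxide form the standard sequence to o-silylaryl triflates, and exchange at −78 °C is faster than any MOM-directed deprotonation.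

Step 9
Reactants: 11 β-silyloxy Weinreb amide; 17 o-silylaryl triflate
Product: 20 (2R,3S)-3-[5-bromo-2-(methoxymethoxy)phenyl]-5,7-bis(methoxymethoxy)-2-[4-(methoxymethoxy)phenyl]chroman-4-one, via aryne 18 (not isolated), via tetrahedral adduct 19 (not isolated)
Conditions: 17 (1.5 equiv), KF, 18-crown-6, 4 Å MS, THF, 0 °C to rt; then AcOH, 0 °C
Reagents that add atoms: none
Why: Proposed new method: fluoride removes the O-silyl group of 11 and triggers 1,2-elimination of 17, the free C2 alkoxide adds to aryne 18 at the carbon remote from the flanking MOM ether (O1–C8a), and the aryl anion so placed at C4a attacks the Weinreb carbonyl (C4–C4a) to give adduct 19, which should release the ketone only in the cold acetic acid quench. The closest known reaction types are the aryne annulations of salicylate esters to xanthones and of N–H β-lactams to 2,3-dihydroquinolin-4-ones, together with the O-arylation of aliphatic alcohols by arynes, whereas an aliphatic β-silyloxy amide has not served as the partner. Ring C closes in the 6-exo-trig mode after an intermolecular first bond. No bond at C2 or C3 is made or broken, so (2R,3S) comes unchanged from the anti-aldol unit, both aryl groups sit equatorial in the closing chair, trans is also the thermodynamic arrangement should C3 enolise, and the transient C4 centre of 19 is lost on collapse. The step needs attack of oxygen at C8a and not at C4a, which the inductively withdrawing C5 oxygen secures by distorting the aryne and stabilising the carbanion beside it. It also needs acyl capture to outrun proton transfer and retro-aldol cleavage, which the proton-free medium, the weakly acidifying amide (a much poorer enolate leaving group than an imide or ester) and the persistence of 19 (no ketone and no free base beside fluoride) are meant to secure.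

Step 10
Reactants: 21 2,4-dihydroxybenzaldehyde
Product: 22 2,4-bis(methoxymethoxy)benzaldehyde
Conditions: NaH, MOMCl, DMF, 0 °C to rt
Reagents that add atoms: chloromethyl methyl ether (MOMCl), COCCl
Why: Williamson-type double O-alkylation, for which NaH is chosen because the hydrogen-bonded 2-hydroxyl group resists weaker bases.

Step 11
Reactants: 22 2,4-bis(methoxymethoxy)benzaldehyde
Product: 23 1-[2,4-bis(methoxymethoxy)phenyl]prop-2-en-1-ol (racemic)
Conditions: CH2=CHMgBr, THF, −78 to 0 °C; aq. NH4Cl
Reagents that add atoms: vinylmagnesium bromide, C=C[Mg]Br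
Why: 1,2-Addition of a Grignard reagent to the aldehyde gives the allylic alcohol, whose new carbinol centre is racemic and is erased in step 12.

Step 12
Reactants: 23 1-[2,4-bis(methoxymethoxy)phenyl]prop-2-en-1-ol
Product: 24 1-[2,4-bis(methoxymethoxy)phenyl]prop-2-en-1-one
Conditions: MnO2, CH2Cl2, rt
Reagents that add atoms: none
Why: MnO2 oxidation is selective for allylic and benzylic alcohols and is neutral, so the acid-labile MOM ethers and the polymerisable enone should survive.

Step 13
Reactants: 20 bromo-flavanone; 24 aryl vinyl ketone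
Product: 25 (2R,3S)-3-{5-[(E)-3-[2,4-bis(methoxymethoxy)phenyl]-3-oxoprop-1-enyl]-2-(methoxymethoxy)phenyl}-5,7-bis(methoxymethoxy)-2-[4-(methoxymethoxy)phenyl]chroman-4-one
Conditions: Pd[P(t-Bu)3]2 (5 mol %), Cy2NMe, 1,4-dioxane, rt to 40 °C
Reagents that add atoms: none
Why: Heck reaction: oxidative addition of the aryl bromide, syn insertion at the unsubstituted enone terminus and syn β-hydride elimination give the (E)-chalcone, and the bulky electron-rich phosphine lets the electron-rich bromide react near room temperature, where the hindered amine should neither open ring C nor disturb the trans (thermodynamic) C2/C3 pair.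

Step 14
Reactants: 25 hexa-MOM ether of the target
Product: 26 target, (2R,3S)-3-{5-[(E)-3-(2,4-dihydroxyphenyl)-3-oxoprop-1-enyl]-2-hydroxyphenyl}-5,7-dihydroxy-2-(4-hydroxyphenyl)chroman-4-one
Conditions: HCl (cat.), MeOH/THF, 45 °C
Reagents that add atoms: none
Why: Acid-catalysed acetal exchange with methanol removes all six MOM groups, leaves the enone intact unlike hydrogenolysis, avoids the phenoxide-triggered opening of ring C that racemises flavanones in base, and can only return C3 to its favoured trans arrangement if it enolises.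

Compound list
1 | 2-(5-bromo-2-hydroxyphenyl)acetic acid | OC(=O)Cc1cc(Br)ccc1O | starting material
2 | methoxymethyl 2-[5-bromo-2-(methoxymethoxy)phenyl]acetate | COCOC(=O)Cc1cc(Br)ccc1OCOC | intermediate
3 | 2-[5-bromo-2-(methoxymethoxy)phenyl]acetic acid | OC(=O)Cc1cc(Br)ccc1OCOC | intermediate
4 | (R)-4-benzyloxazolidin-2-one | O=C1N[C@H](Cc2ccccc2)CO1 | starting material
5 | 2-[5-bromo-2-(methoxymethoxy)phenyl]acetic pivalic anhydride | CC(C)(C)C(=O)OC(=O)Cc1cc(Br)ccc1OCOC | intermediate
6 | (R)-4-benzyl-3-{2-[5-bromo-2-(methoxymethoxy)phenyl]acetyl}oxazolidin-2-one | O=C(Cc1cc(Br)ccc1OCOC)N1[C@H](Cc2ccccc2)COC1=O | intermediate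
7 | 4-(methoxymethoxy)benzaldehyde | O=Cc1ccc(OCOC)cc1 | starting material
8 | O-trimethylsilyl ether of 9, (2S,3R) | O=C(N1[C@H](Cc2ccccc2)COC1=O)[C@@H](c1cc(Br)ccc1OCOC)[C@@H](O[Si](C)(C)C)c1ccc(OCOC)cc1 | intermediate
9 | (R)-4-benzyl-3-{(2S,3R)-2-[5-bromo-2-(methoxymethoxy)phenyl]-3-hydroxy-3-[4-(methoxymethoxy)phenyl]propanoyl}oxazolidin-2-one | O=C(N1[C@H](Cc2ccccc2)COC1=O)[C@@H](c1cc(Br)ccc1OCOC)[C@@H](O)c1ccc(OCOC)cc1 | intermediate
10 | (2S,3R)-2-[5-bromo-2-(methoxymethoxy)phenyl]-3-hydroxy-N-methoxy-3-[4-(methoxymethoxy)phenyl]-N-methylpropanamide | CON(C)C(=O)[C@@H](c1cc(Br)ccc1OCOC)[C@@H](O)c1ccc(OCOC)cc1 | intermediate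
11 | (2S,3R)-2-[5-bromo-2-(methoxymethoxy)phenyl]-N-methoxy-3-[4-(methoxymethoxy)phenyl]-N-methyl-3-(trimethylsilyloxy)propanamide | CON(C)C(=O)[C@@H](c1cc(Br)ccc1OCOC)[C@@H](O[Si](C)(C)C)c1ccc(OCOC)cc1 | intermediate
12 | phloroglucinol | Oc1cc(O)cc(O)c1 | starting material
13 | 3,5-bis(methoxymethoxy)phenol | COCOc1cc(O)cc(OCOC)c1 | intermediate
14 | 2-bromo-3,5-bis(methoxymethoxy)phenol | COCOc1cc(O)c(Br)c(OCOC)c1 | intermediate
15 | [2-bromo-3,5-bis(methoxymethoxy)phenoxy]trimethylsilane | COCOc1cc(O[Si](C)(C)C)c(Br)c(OCOC)c1 | intermediate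
16 | lithium 3,5-bis(methoxymethoxy)-2-(trimethylsilyl)phenoxide | COCOc1cc([O-])c([Si](C)(C)C)c(OCOC)c1.[Li+] | intermediate
17 | 3,5-bis(methoxymethoxy)-2-(trimethylsilyl)phenyl trifluoromethanesulfonate | COCOc1cc(OS(=O)(=O)C(F)(F)F)c([Si](C)(C)C)c(OCOC)c1 | intermediate
18 | 3,5-bis(methoxymethoxy)benzyne (1,2-didehydrobenzene) | COCOC1=CC(OCOC)=CC#C1 | intermediate
19 | potassium (2R,3S)-3-[5-bromo-2-(methoxymethoxy)phenyl]-4-[methoxy(methyl)amino]-5,7-bis(methoxymethoxy)-2-[4-(methoxymethoxy)phenyl]chroman-4-olate (C4 undefined) | Brc1ccc(OCOC)c([C@@H]2C([O-])(N(C)OC)c3c(OCOC)cc(OCOC)cc3O[C@H]2c2ccc(OCOC)cc2)c1.[K+] | intermediate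
20 | (2R,3S)-3-[5-bromo-2-(methoxymethoxy)phenyl]-5,7-bis(methoxymethoxy)-2-[4-(methoxymethoxy)phenyl]chroman-4-one (trans) | Brc1ccc(OCOC)c([C@@H]2C(=O)c3c(OCOC)cc(OCOC)cc3O[C@H]2c2ccc(OCOC)cc2)c1 | intermediate
21 | 2,4-dihydroxybenzaldehyde | O=Cc1ccc(O)cc1O | starting material
22 | 2,4-bis(methoxymethoxy)benzaldehyde | O=Cc1ccc(OCOC)cc1OCOC | intermediate
23 | 1-[2,4-bis(methoxymethoxy)phenyl]prop-2-en-1-ol (racemic) | C=CC(O)c1ccc(OCOC)cc1OCOC | intermediate
24 | 1-[2,4-bis(methoxymethoxy)phenyl]prop-2-en-1-one | C=CC(=O)c1ccc(OCOC)cc1OCOC | intermediate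
25 | hexa-MOM ether of the target, (2R,3S), (E) | O=C(/C=C/c1ccc(OCOC)c([C@@H]2C(=O)c3c(OCOC)cc(OCOC)cc3O[C@H]2c2ccc(OCOC)cc2)c1)c1ccc(OCOC)cc1OCOC | intermediate
26 | (2R,3S)-3-{5-[(E)-3-(2,4-dihydroxyphenyl)-3-oxoprop-1-enyl]-2-hydroxyphenyl}-5,7-dihydroxy-2-(4-hydroxyphenyl)chroman-4-one | O=C(/C=C/c1ccc(O)c([C@@H]2C(=O)c3c(O)cc(O)cc3O[C@H]2c2ccc(O)cc2)c1)c1ccc(O)cc1O | target

Total step count: 14. Longest linear sequence: 8 steps (1, 2, 3, 4, 5, 9, 13, 14).

Steps most likely to fail

1. Step 9.
- What may go wrong: the free alkoxide may fragment by retro-aldol cleavage before it meets the short-lived aryne. The aryl anion may be protonated before acyl capture. The adduct may collapse early, followed by base-induced opening of ring C and erosion of the configuration at C2.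
- Fallback (known chemistry, the two bonds made one after the other): it sets out from 9. The free alcohol is O-arylated with the aryne generated from 17 (KF, 18-crown-6, THF, −20 °C). This is the O–H insertion of an aliphatic alcohol, in which the aryl anion is simply protonated, and it gives the 3,5-bis(methoxymethoxy)phenyl ether imide F1.
- LiOH/H2O2 (THF/H2O, 0 °C) then removes the auxiliary to give the β-aryloxy acid F2.
- (CF3CO)2O in CH2Cl2 at 0 °C closes ring C by intramolecular Friedel–Crafts acylation at either of the two equivalent positions ortho to the ether oxygen. The route is rejoined at 20.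

2. Step 3.
- What may go wrong: anti and facial selectivity may erode because the ortho-oxygenated aryl group can disturb the chelated enolate. Et3N may also epimerise the acidic α-position.
- Fallback: it sets out from 6 (with 7). The dibutylboron (Z)-enolate (Bu2BOTf, iPr2NEt, CH2Cl2, −78 to 0 °C, H2O2 work-up) undergoes the Evans syn-aldol reaction through a closed chair. This gives the (2R,3R) syn-aldol imide F3, which has the same carbinol configuration as 9.
- The operations of steps 4, 5 and 9 then lead through the syn Weinreb amide F4, its trimethylsilyl ether F5 and the cis tetrahedral adduct F6 to the cis-(2R,3R)-flavanone F7.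
- Et3N in CH2Cl2 at rt equilibrates the acidic C3 position to the diequatorial trans isomer, so that C3 is set by thermodynamic control from C2. The route is rejoined at 20.

3. Step 13.
- What may go wrong: the vinyl ketone may polymerise in the presence of phosphine and amine. Oxidative addition of the electron-rich bromide may be sluggish and force heating. The amine may then induce β-elimination that opens ring C.
- Fallback (base-free): it sets out from 20. Stille coupling with tributyl(vinyl)stannane (Pd(PPh3)4, toluene, 90 °C) gives the vinylarene flavanone F8.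
- Cross metathesis of F8 with 24 (second-generation Hoveyda–Grubbs catalyst, CH2Cl2, 40 °C) builds the (E)-enone under neutral conditions. The route is rejoined at 25.

Further compounds
F1 | step 9 | (R)-4-benzyl-3-{(2S,3R)-3-[3,5-bis(methoxymethoxy)phenoxy]-2-[5-bromo-2-(methoxymethoxy)phenyl]-3-[4-(methoxymethoxy)phenyl]propanoyl}oxazolidin-2-one | O=C(N1[C@H](Cc2ccccc2)COC1=O)[C@@H](c1cc(Br)ccc1OCOC)[C@@H](Oc1cc(OCOC)cc(OCOC)c1)c1ccc(OCOC)cc1
F2 | step 9 | (2S,3R)-3-[3,5-bis(methoxymethoxy)phenoxy]-2-[5-bromo-2-(methoxymethoxy)phenyl]-3-[4-(methoxymethoxy)phenyl]propanoic acid | OC(=O)[C@@H](c1cc(Br)ccc1OCOC)[C@@H](Oc1cc(OCOC)cc(OCOC)c1)c1ccc(OCOC)cc1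
F3 | step 3 | (R)-4-benzyl-3-{(2R,3R)-2-[5-bromo-2-(methoxymethoxy)phenyl]-3-hydroxy-3-[4-(methoxymethoxy)phenyl]propanoyl}oxazolidin-2-one | O=C(N1[C@H](Cc2ccccc2)COC1=O)[C@H](c1cc(Br)ccc1OCOC)[C@@H](O)c1ccc(OCOC)cc1
F4 | step 3 | (2R,3R)-2-[5-bromo-2-(methoxymethoxy)phenyl]-3-hydroxy-N-methoxy-3-[4-(methoxymethoxy)phenyl]-N-methylpropanamide | CON(C)C(=O)[C@H](c1cc(Br)ccc1OCOC)[C@@H](O)c1ccc(OCOC)cc1
F5 | step 3 | (2R,3R)-2-[5-bromo-2-(methoxymethoxy)phenyl]-N-methoxy-3-[4-(methoxymethoxy)phenyl]-N-methyl-3-(trimethylsilyloxy)propanamide | CON(C)C(=O)[C@H](c1cc(Br)ccc1OCOC)[C@@H](O[Si](C)(C)C)c1ccc(OCOC)cc1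
F6 | step 3 | potassium (2R,3R)-3-[5-bromo-2-(methoxymethoxy)phenyl]-4-[methoxy(methyl)amino]-5,7-bis(methoxymethoxy)-2-[4-(methoxymethoxy)phenyl]chroman-4-olate | Brc1ccc(OCOC)c([C@H]2C([O-])(N(C)OC)c3c(OCOC)cc(OCOC)cc3O[C@H]2c2ccc(OCOC)cc2)c1.[K+]
F7 | step 3 | (2R,3R)-3-[5-bromo-2-(methoxymethoxy)phenyl]-5,7-bis(methoxymethoxy)-2-[4-(methoxymethoxy)phenyl]chroman-4-one (cis) | Brc1ccc(OCOC)c([C@H]2C(=O)c3c(OCOC)cc(OCOC)cc3O[C@H]2c2ccc(OCOC)cc2)c1
F8 | step 13 | (2R,3S)-5,7-bis(methoxymethoxy)-3-[2-(methoxymethoxy)-5-vinylphenyl]-2-[4-(methoxymethoxy)phenyl]chroman-4-one | C=Cc1ccc(OCOC)c([C@@H]2C(=O)c3c(OCOC)cc(OCOC)cc3O[C@H]2c2ccc(OCOC)cc2)c1
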